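The data are simulated from invented constants; scatter was added.

The easy step comes first: starting material takes up reagent and gives single product, which these runs do not read. Behind it, if the candidate steps hold, single product goes on to bis adduct and bis adduct to tris adduct, each step using the same dissolved reagent, which is supplied from the gas.

the same everywhere: gas 95 mM (held)
- blue: starting material 1.5 M; temperature 25 °C; run made earlier
- red: starting material 2.4 M; temperature 36 °C; run made earlier
- eta: starting material 1.1 M; at 20 °C until 8.0 h, from then on at 40 °C; time 10 h
- alpha: starting material 1.1 M; temperature 40 °C; time 10 h
- zeta: starting material 1.1 M; temperature 20 °C; time 10 h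

| run | time / h | bis adduct / % | starting material / % |
|---|---|---|---|
| blue | 2.00 | 0 | 91.3 |
| blue | 5.00 | 4.0 | 82.4 |
| blue | 10.0 | 14.1 | 65.7 |
| blue | 15.0 | 23.2 | 52.0 |
| blue | 20.0 | 26.9 | 43.6 |
| red | 0.833 | 2.1 | 95.8 |
| red | 2.50 | 2.2 | 85.5 |
| red | 5.00 | 8.1 | 75.2 |
| red | 8.00 | 13.7 | 63.1 |
| red | 10.0 | 19.6 | 55.9 |

(readings scatter by 1 percentage point)

1. the flask that comes out highest in amount of bis adduct, in percent of the starting material charged, or "all alike" when all lie within 1.5 percentage points (eta / alpha / zeta / all alike)
2. bis adduct at the end, in percent of the starting material charged, eta
3. bis adduct at the end, in percent of the starting material charged, alpha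
4. bis adduct at the end, in percent of the starting material charged, zeta

- what is said of bis adduct includes crystals
- crystals is a solid; its amount is given per volume of the solution
- at the start none of reagent is dissolved
- candidate steps: starting material + reagent -> single product; reagent + single product -> bis adduct; reagent + bis adduct -> tris adduct; gas <-> reagent; crystals <-> bis adduct

In the first instants no reagent is dissolved, and bis adduct must wait for single product: at 2.00 h the blue run has lost 8.70% of its starting material while bis adduct reads 0%. In the middle, at 10.0 h, blue has lost 34.3%, of which bis adduct holds 14.1%; the other 20.2% must be single product or tris adduct. Towards the end, blue's ratio of bis adduct to starting material lost reads 0.483 at 15.0 h and 0.477 at 20.0 h. The earlier ratio applied to the later loss gives 27.3% bis adduct against the 26.9% read, a gap of 0.36 percentage points beside a scatter of 1 point, so we read no trend from this pair.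

Reagent concentration stands in each of these rates, so dividing the rate of bis adduct formation by the rate of loss of starting material cancels it, and time with it. The ratio then follows how far a flask has gone, not the clock. At 10.0 h it reads 0.411 in blue and 0.444 in red, despite their different charges and temperatures. We carry the mean of these readings, the yield on converted starting material (integral selectivity) Y = 0.428.

Our own reckoning takes alpha, warmer than red, to lose at least red's 44.1%, so Y gives at least 18.9% bis adduct in alpha. The forecast, with a first-order loss “independent of charge”, names alpha highest and gives eta 12.5%, alpha 21% (17% to 25%) and zeta 11%, so its alpha stands above our bound.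

The flasks give eta 14.4%, alpha 27.0% and zeta 9.36%. Alpha is highest, as forecast, and eta and zeta lie inside the forecast's ranges, but alpha stands 6 points above its forecast.

    starting material + reagent → single product (k = 0.0370 /M/min, Ea = 65.0 kJ/mol)
    reagent + single product → bis adduct (k = 0.110 /M/min, Ea = 61.0 kJ/mol)
    reagent + bis adduct → tris adduct (k = 0.0520 /M/min, Ea = 72.0 kJ/mol)
    gas ⇌ reagent, rate k4*(csat - [reagent]) (kL = 0.0500 /min)
    crystals ⇌ bis adduct, rate k5*(cs5 - [bis adduct]) while solid is left; crystals form when [bis adduct] > cs5 (solubility = 0.320 M, k = 0.140 /min)
    (constants at 40 °C)

Alpha keeps 37% of its starting material, so Y gives 27.0% bis adduct, against 27.0% found. The forecast's 21% divided by Y means a loss of 49.1%, whereas alpha lost 63.0%, so forecast and flask part on how much starting material went. Left until 15 h, the zeta flask keeps 62.2% of its starting material, so Y gives 16.2%, and that flask holds 16.1% bis adduct.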